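**Plan**

- Numbering of the target: quinone C1(=O) lies between C2 (side chain) and C6 (H); C4(=O) lies between C3(OMe) and C5(OMe). The retrosynthesis cuts O=C1 (back to the para C–H of a 2,6-dimethoxyphenol), the aryl–C(=O) bond of the side chain (back to a nitrile), both ring C=C bonds C2=C3 and C5=C6 in one stroke, and the formyl–alkyne bond of the resulting ynal.
- Enabling feature: C3–C4(=O)–C5 with its two methoxy groups is a mirror-symmetric MeO–C–C(=O)–C–OMe triad, i.e. 1,3-dimethoxyacetone acting as a two-fold carbon nucleophile. C2 and C6 stand 1,3 across C1 and map onto the β-alkyne carbon and the formyl carbon of a 2-ynal; C1 is left as the only free position para to the phenolic OH.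
- Forward: formylation of pent-4-ynenitrile gives the cyano-ynal; one base-mediated [3+3] operation builds the whole benzenoid ring (the only ring formed). The nitrile, carried through that step as a non-enolizable latent ketone, is then arylated with the Grignard reagent, and Teuber oxidation at C1 gives the quinone.
- Stereochemistry: the target has no stereocentre and no stereogenic double bond; the transient centres and alkene geometry of the annulation intermediates are erased on aromatization.

Key step: step 2

Remark: pent-4-ynenitrile, 1,3-dimethoxypropan-2-one and 3,4-dimethoxyphenylmagnesium bromide (THF solution) are taken as purchased reagents.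

**Step 1**
Reactants: 1 pent-4-ynenitrile
Product: 4 6-oxohex-4-ynenitrile, via lithium acetylide 2 (not isolated), via lithium hemiaminal alkoxide 3 (not isolated)
Conditions: n-BuLi (1.0 equiv), THF, −78 °C; DMF (2 equiv), −78 → 0 °C; poured into cold 1 M HCl/Et2O
Reagents that add atoms: N,N-dimethylformamide, CN(C)C=O
Why: The acetylenic C–H is by far the most acidic site, so n-BuLi should give the acetylide without touching the nitrile at −78 °C, and formylation with DMF (Bouveault-type aldehyde synthesis) stops at the tetrahedral alkoxide, which releases the ynal only in the acidic inverse quench that also keeps dimethylamine protonated.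

**Step 2**
Reactants: 4 6-oxohex-4-ynenitrile; 5 1,3-dimethoxypropan-2-one
Product: 8 3-(3-hydroxy-2,4-dimethoxyphenyl)propanenitrile, via Michael adduct 6 (not isolated), via cyclic aldol 7 (not isolated)
Conditions: 5 (2 equiv), KOtBu (1.3 equiv), THF/t-BuOH, −20 °C, slow addition of 4; then 55 °C, Ar; AcOH quench
Reagents that add atoms: none
Why: The potassium enolate of 5 should add in conjugate fashion to C4 of 4 (the alkyne carbon that carries the cyanoethyl chain; an aldolate formed at the formyl group can revert under these equilibrating conditions) to give 6, held as a delocalized dienolate, whose second methoxy-bearing carbon then attacks the formyl group to give 7, and 7 loses water and enolizes to the potassium phenoxide of 8. The closest known reaction type is the base-mediated Michael addition/aldol condensation benzannulation of acetonedicarboxylate anions with conjugated alkynals, backed by the classical phenol synthesis from ketones with two α-CH groups and malonaldehyde-type 1,3-dielectrophiles. The only ring is closed by a 6-(enolendo)-exo-trig aldol addition. No stereocentre is carried on, since the centres of 6 and 7 and the alkene geometry of 6 (labile through the dienolate) are erased on aromatization. The step needs site selectivity in both bond formations and the substrates supply it: 5 is mirror-symmetric, so either methoxy-bearing carbon may attack first with the same outcome; the formyl group has no α-hydrogen and is the only electrophile that the remaining nucleophilic carbon can reach through a six-membered ring; and the chain ends in a nitrile, whose α-hydrogens are far less acidic than those of 5 and which is inert to the enolate. Aromatization to the phenoxide makes the sequence irreversible.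

**Step 3**
Reactants: 8 3-(3-hydroxy-2,4-dimethoxyphenyl)propanenitrile; 9 3,4-dimethoxyphenylmagnesium bromide
Product: 11 1-(3,4-dimethoxyphenyl)-3-(3-hydroxy-2,4-dimethoxyphenyl)propan-1-one, via magnesium ketimide 10 (not isolated)
Conditions: 9 (3.5 equiv), CuBr (5 mol%), THF, 0 °C → reflux; then 2 M HCl, rt
Reagents that add atoms: water, O
Why: Grignard addition to a nitrile: the first equivalent forms the magnesium phenoxide, a further one adds once to the nitrile (CuBr favours addition over α-deprotonation), the N-magnesio ketimide cannot add a second time, and acidic hydrolysis should give the aryl ketone.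

**Step 4**
Reactants: 11 1-(3,4-dimethoxyphenyl)-3-(3-hydroxy-2,4-dimethoxyphenyl)propan-1-one
Product: 12 evelynin
Conditions: (KSO3)2NO (2.5 equiv), KH2PO4, H2O/acetone, 0 °C → rt
Reagents that add atoms: potassium nitrosodisulfonate (KSO3)2NO, [K+].[K+].[O-]S(=O)(=O)N([O])S(=O)(=O)[O-]
Why: Teuber oxidation: the nitroxide abstracts the phenolic hydrogen, a second equivalent adds to the aryloxyl radical at the only free para position (both ortho positions carry methoxy groups) and loss of HN(SO3K)2 should give the p-quinone, while the non-phenolic dimethoxyphenyl ketone is inert.

**Compound list**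

1 | pent-4-ynenitrile | C#CCCC#N | starting material
2 | 5-lithiopent-4-ynenitrile (lithium acetylide) | [Li]C#CCCC#N | intermediate (not isolated)
3 | lithium 5-cyano-1-(dimethylamino)pent-2-yn-1-olate (hemiaminal alkoxide) | N#CCCC#CC(O[Li])N(C)C | intermediate (not isolated)
4 | 6-oxohex-4-ynenitrile | N#CCCC#CC=O | intermediate
5 | 1,3-dimethoxypropan-2-one | COCC(=O)COC | starting material
6 | (2Z)-3-(2-cyanoethyl)-4,6-dimethoxy-5-oxohex-2-enal (racemic; alkene geometry labile) | COCC(=O)C(OC)/C(CCC#N)=C\C=O | intermediate (not isolated)
7 | 3-(3-hydroxy-4,6-dimethoxy-5-oxocyclohex-1-en-1-yl)propanenitrile (mixture of diastereomers) | COC1C(O)C=C(CCC#N)C(OC)C1=O | intermediate (not isolated)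
8 | 3-(3-hydroxy-2,4-dimethoxyphenyl)propanenitrile | COc1ccc(CCC#N)c(OC)c1O | intermediate
9 | 3,4-dimethoxyphenylmagnesium bromide | COc1ccc([Mg]Br)cc1OC | starting material
10 | N-bromomagnesio ketimide of 11 as its bromomagnesium phenoxide | COc1ccc(CCC(=N[Mg]Br)c2ccc(OC)c(OC)c2)c(OC)c1O[Mg]Br | intermediate (not isolated)
11 | 1-(3,4-dimethoxyphenyl)-3-(3-hydroxy-2,4-dimethoxyphenyl)propan-1-one | COc1ccc(CCC(=O)c2ccc(OC)c(OC)c2)c(OC)c1O | intermediate
12 | evelynin, 2-[3-(3,4-dimethoxyphenyl)-3-oxopropyl]-3,5-dimethoxycyclohexa-2,5-diene-1,4-dione | COC1=CC(=O)C(CCC(=O)c2ccc(OC)c(OC)c2)=C(OC)C1=O | target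

Total step count: 4. Longest linear sequence: 4 steps (1 → 4 → 8 → 11 → 12).

**Steps most likely to fail**

1. Step 2. What may go wrong: kinetic addition of the enolate to the formyl group followed by dehydration would lead to a cross-conjugated enynone that has no leaving group at the alkyne carbon and closes only sluggishly; base-induced prototropic isomerization and oligomerization of the ynal would also consume the electrophile. The fallback sets out from 4 and comes back at 8. Compound 4 would first be treated with morpholine (1.05 equiv, EtOH, 0 °C); aza-Michael addition should give the stable vinylogous formamide (4E)-4-(morpholin-4-yl)-6-oxohex-4-enenitrile F1. F1 would then be condensed with 5 (NaOMe, MeOH, reflux, Ar). Knoevenagel-type condensation at the formyl group, 6π-electrocyclization of the resulting aminotrienolate and loss of morpholine (the known aminoacrolein/ketone phenol synthesis) should give 8.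

2. Step 3. What may go wrong: deprotonation α to the nitrile by the Grignard reagent in place of addition, self-condensation of the nitrile anion, or stalling because the magnesium phenoxide precipitates. The fallback sets out from 8 and comes back at 11. The nitrile would be hydrolysed (NaOH, H2O/EtOH, reflux, Ar; then acid) to 3-(3-hydroxy-2,4-dimethoxyphenyl)propanoic acid F2. Coupling with N,O-dimethylhydroxylamine hydrochloride (EDC·HCl, HOBt, i-Pr2NEt, CH2Cl2) would give 3-(3-hydroxy-2,4-dimethoxyphenyl)-N-methoxy-N-methylpropanamide F3. Treatment with 9 (3 equiv, THF, 0 °C; acidic quench) should give 11 through the stable magnesium chelate.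

3. Step 1. What may go wrong: addition of n-BuLi or of the acetylide to the nitrile, deprotonation α to the nitrile with self-condensation, conjugate addition of liberated dimethylamine during the quench, or loss of the small, labile ynal on isolation. The fallback sets out from 1 and comes back at 4 and avoids organolithium chemistry. Compound 1 would be condensed with triethyl orthoformate (ZnI2 cat., neat, 140 °C, ethanol distilled off) to the acetylenic acetal 6,6-diethoxyhex-4-ynenitrile F4. This can be purified and stored, and would be hydrolysed just before use (HCO2H, or dilute H2SO4 in acetone/H2O, rt) to 4.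

**Further compounds**

F1 | step 2 | (4E)-4-(morpholin-4-yl)-6-oxohex-4-enenitrile | O=C/C=C(/N1CCOCC1)CCC#N
F2 | step 3 | 3-(3-hydroxy-2,4-dimethoxyphenyl)propanoic acid | COc1ccc(CCC(=O)O)c(OC)c1O
F3 | step 3 | 3-(3-hydroxy-2,4-dimethoxyphenyl)-N-methoxy-N-methylpropanamide | COc1ccc(CCC(=O)N(C)OC)c(OC)c1O
F4 | step 1 | 6,6-diethoxyhex-4-ynenitrile | CCOC(OCC)C#CCCC#N
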